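**Plan**

- Retrosynthesis: the C12–O6 lactone is cut first (oxidative lactonisation of a 6,12-diol), then C2–C3. With the carbocycle numbered C1 (ketone) to C10 (quaternary, methyl C14), the furanone ring is O/C3/C2/C1/C10 and its O–C3 bond is an acyl–oxygen bond in disguise. Cutting C2–C3 therefore unfolds the furanone-bridged cyclodecadiene into a nine-membered lactone (O, C3–C10) of the C10 tertiary alcohol, with an acetyl group (C1, C2) on C10.
- The lactone is then cut at C4=C5 (ring-closing metathesis) and at the ester O–C3, and the chain at C7–C8 (indium Barbier allylation). This leaves fragment A (C8–C10, C1, C2, C14), fragment B (C5–C7, C11–C13) and fragment C (C3, C4, C15).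
- Forward: A + B give a cis-lactone (C7–C8); reduction, silylation and tigloylation follow; the C10 hydroxyl is esterified with C; alkyne hydration unveils the ketone; metathesis closes the nonenolide; the Claisen condensation makes the furanone and the ten-membered ring at once; desilylation, lactonisation and PMB removal finish.
- Stereochemistry: C10 comes from (R)-citramalic acid and C6 from (S)-but-3-ene-1,2-diol. C7 and C8 come from the Barbier step (syn addition, face set by C6). Z-C4=C5 is enforced by the ring; the key step creates no stereocentre.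

Key step: step 20

Remark: read from the SMILES, H-6, H-7 and H-8 lie on the same face of the carbocycle (6S,7R,8R,10R; cis-fused 6,12-lactone with the 8-acyloxy group cis to it), and the route is built for exactly this isomer; (R)-citramalic acid and (S)-but-3-ene-1,2-diol are taken as purchasable in enantiopure form.

Abbreviations: TBS = tert-butyldimethylsilyl; PMB = 4-methoxybenzyl. C-numbers in the text are those of the target carbocycle.

**Fragment A**

Step 1
Reactants: 1 (R)-citramalic acid
Product: 2 2-[(4R)-2,2,4-trimethyl-5-oxo-1,3-dioxolan-4-yl]acetic acid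
Conditions: Me2C(OMe)2, TsOH·H2O (cat.), acetone, rt
Reagents that add atoms: 2,2-dimethoxypropane COC(C)(C)OC
Why: Acid-catalysed transacetalisation ties the α-hydroxy acid into the five-membered dioxolanone (favoured over the six-membered ring from the β-carboxyl), which differentiates the two carboxyl groups without touching the quaternary centre.

Step 2
Reactants: 2 2-[(4R)-2,2,4-trimethyl-5-oxo-1,3-dioxolan-4-yl]acetic acid
Product: 4 (3R)-3-hydroxy-3-methyloxolan-2-one, via hydroxyethyl dioxolanone 3 (not isolated)
Conditions: BH3·SMe2, THF, 0 °C → rt; H2O quench; then TsOH·H2O (cat.), CH2Cl2, rt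
Reagents that add atoms: none
Why: Borane reduces a free carboxylic acid much faster than the dioxolanone ester, and the primary alcohol of 3 then attacks the dioxolanone carbonyl under acid (translactonisation with loss of acetone) to give the γ-lactone.

Step 3
Reactants: 4 (3R)-3-hydroxy-3-methyloxolan-2-one
Product: 5 (3R)-3-methyloxolane-2,3-diol (lactol as anomers)
Conditions: iBu2AlH (2.2 equiv), CH2Cl2, −78 °C; aq. potassium sodium tartrate
Reagents that add atoms: none
Why: Partial reduction of a γ-lactone with iBu2AlH at −78 °C stops at the aluminium hemiacetal (the first equivalent is consumed by the tertiary hydroxyl), which gives the lactol on work-up.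

Step 4
Reactants: 5 (3R)-3-methyloxolane-2,3-diol
Product: 6 (3R)-3-methylpent-4-yne-1,3-diol
Conditions: dimethyl (1-diazo-2-oxopropyl)phosphonate, K2CO3, MeOH, 0 °C → rt
Reagents that add atoms: dimethyl (1-diazo-2-oxopropyl)phosphonate CC(=O)C(=[N+]=[N-])P(=O)(OC)OC
Why: Seyferth–Gilbert homologation in the Ohira–Bestmann variant converts the open-chain α-hydroxy aldehyde form of the lactol into the terminal alkyne, the robust mask of the C1/C2 acetyl group; the adjacent centre is quaternary and cannot epimerise.

Step 5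
Reactants: 6 (3R)-3-methylpent-4-yne-1,3-diol
Product: 7 (3R)-3-hydroxy-3-methylpent-4-ynal
Conditions: TEMPO (cat.), PhI(OAc)2, CH2Cl2, rt; used crude
Reagents that add atoms: none
Why: The TEMPO/PhI(OAc)2 oxoammonium oxidation takes primary alcohols to aldehydes without over-oxidation and cannot oxidise the tertiary propargylic alcohol.

**Fragment B**

Step 6
Reactants: 8 (2S)-but-3-ene-1,2-diol
Product: 9 (3S)-3,4-bis[(tert-butyldimethylsilyl)oxy]but-1-ene
Conditions: TBSCl, imidazole, DMF, rt
Reagents that add atoms: tert-butyldimethylsilyl chloride CC(C)(C)[Si](C)(C)Cl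
Why: Standard imidazole-promoted silylation of both hydroxyl groups.

Step 7
Reactants: 9 (3S)-3,4-bis[(tert-butyldimethylsilyl)oxy]but-1-ene
Product: 10 (2S)-2-[(tert-butyldimethylsilyl)oxy]but-3-en-1-ol
Conditions: HF·pyridine, pyridine, THF, 0 °C
Reagents that add atoms: none
Why: Under buffered HF·pyridine the primary silyl ether is cleaved well before the secondary allylic one (selective monodesilylation), and the acidic medium excludes silyl migration.

Step 8
Reactants: 10 (2S)-2-[(tert-butyldimethylsilyl)oxy]but-3-en-1-ol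
Product: 11 (2S)-2-[(tert-butyldimethylsilyl)oxy]but-3-enal
Conditions: Dess–Martin periodinane, pyridine, CH2Cl2, 0 °C; used at once
Reagents that add atoms: none
Why: Dess–Martin oxidation under pyridine buffer is fast and non-basic, which should keep the α-silyloxy β,γ-unsaturated aldehyde from epimerising or moving into conjugation.

Step 9
Reactants: 11 (2S)-2-[(tert-butyldimethylsilyl)oxy]but-3-enal; 12 methyl propiolate
Product: 14 methyl (4S)-4-[(tert-butyldimethylsilyl)oxy]-3-hydroxy-2-methylidenehex-5-enoate (C3 epimers), via vinylalane 13 (not isolated)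
Conditions: 12, iBu2AlH, NMO, THF, 0 °C; then 11, 0 °C → rt
Reagents that add atoms: none
Why: Hydroalumination of the propiolate gives the α-aluminoacrylate 13, which adds to the aldehyde to give the Morita–Baylis–Hillman-type adduct without amine base; the new carbinol centre is left as a mixture because it is destroyed in step 10.

Step 10
Reactants: 14 methyl (4S)-4-[(tert-butyldimethylsilyl)oxy]-3-hydroxy-2-methylidenehex-5-enoate
Product: 15 methyl (2Z,4S)-2-(bromomethyl)-4-[(tert-butyldimethylsilyl)oxy]hexa-2,5-dienoate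
Conditions: NBS, Me2S, CH2Cl2, 0 °C → rt
Reagents that add atoms: N-bromosuccinimide O=C1CCC(=O)N1Br
Why: The sulfonium-activated hydroxyl is displaced by bromide with allylic transposition (SN2′), which gives the (Z)-2-(bromomethyl)alk-2-enoate with the C6 branch trans to the ester; the C6 centre is not involved.

**Union of A and B**

Step 11
Reactants: 7 (3R)-3-hydroxy-3-methylpent-4-ynal; 15 methyl (2Z,4S)-2-(bromomethyl)-4-[(tert-butyldimethylsilyl)oxy]hexa-2,5-dienoate
Product: 18 (4R,5R)-4-[(1S)-1-[(tert-butyldimethylsilyl)oxy]prop-2-en-1-yl]-5-[(2R)-2-hydroxy-2-methylbut-3-yn-1-yl]-3-methylideneoxolan-2-one, via allylindium dibromide 16 (not isolated), via hydroxy ester 17 (not isolated)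
Conditions: In powder, THF/H2O (1:1), rt; then PPTS (cat.), CH2Cl2, rt
Reagents that add atoms: none
Why: Indium-mediated Barbier allylation: the 2-(methoxycarbonyl)allylindium 16 adds through its γ-carbon C7 in a chair transition state with the C6 branch axial, which gives the syn adduct 17 and hence the cis-β,γ-disubstituted α-methylene lactone (C8 set relative to C7), while the C6 centre, with its hydrogen eclipsing the alkene (allylic 1,3-strain) and the silyloxy group outside, should send the aldehyde to the face of C7 anti to the vinyl group (C7 set anti to C6–O); the free tertiary hydroxyl and the alkyne are tolerated in water.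

Step 12
Reactants: 18 cis-lactone
Product: 19 (3R,5R,6R)-6-[(1S)-1-[(tert-butyldimethylsilyl)oxy]prop-2-en-1-yl]-3-methyl-7-methylideneoct-1-yne-3,5,8-triol
Conditions: iBu2AlH (excess), CH2Cl2, −78 → 0 °C; aq. potassium sodium tartrate
Reagents that add atoms: none
Why: iBu2AlH reduces the α-methylene lactone by 1,2-addition through the lactol to the 2-methylene-1,4-diol, which frees C8–OH (secondary) and C12–OH (primary) in differentiated form while alkyne, alkenes and silyl ether are inert.

Step 13
Reactants: 19 triol
Product: 20 (3R,5R,6R)-8-[(tert-butyldimethylsilyl)oxy]-6-[(1S)-1-[(tert-butyldimethylsilyl)oxy]prop-2-en-1-yl]-3-methyl-7-methylideneoct-1-yne-3,5-diol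
Conditions: TBSCl (1.05 equiv), imidazole, CH2Cl2, −20 → 0 °C
Reagents that add atoms: tert-butyldimethylsilyl chloride CC(C)(C)[Si](C)(C)Cl
Why: The primary allylic hydroxyl is silylated far faster than the hindered secondary and the tertiary hydroxyl (chemoselective silylation).

Step 14
Reactants: 20 bis-silyl diol; 21 tiglic acid
Product: 23 (3R,5R,6R)-8-[(tert-butyldimethylsilyl)oxy]-6-[(1S)-1-[(tert-butyldimethylsilyl)oxy]prop-2-en-1-yl]-3-hydroxy-3-methyl-7-methylideneoct-1-yn-5-yl (2E)-2-methylbut-2-enoate, via mixed anhydride 22 (not isolated)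
Conditions: 21, 2,4,6-Cl3C6H2COCl, Et3N, THF, rt; then 20, DMAP, toluene, rt
Reagents that add atoms: none
Why: Yamaguchi esterification through mixed anhydride 22 acylates the secondary C8 hydroxyl, the tertiary propargylic hydroxyl reacting much more slowly, and tiglic acid, the stable E isomer, cannot isomerise under these conditions.

**Fragment C**

Step 15
Reactants: 24 methyl 2-(bromomethyl)prop-2-enoate
Product: 25 methyl 2-{[(4-methoxybenzyl)oxy]methyl}prop-2-enoate
Conditions: 4-MeOC6H4CH2OH, DABCO (cat.), Et3N, CH2Cl2, rt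
Reagents that add atoms: 4-methoxybenzyl alcohol COc1ccc(CO)cc1
Why: The allylic bromide is displaced by the alcohol by way of the DABCO allylammonium salt (double SN2′ substitution), the usual route to 2-(alkoxymethyl)acrylates.

Step 16
Reactants: 25 methyl 2-{[(4-methoxybenzyl)oxy]methyl}prop-2-enoate
Product: 26 2-{[(4-methoxybenzyl)oxy]methyl}prop-2-enoic acid
Conditions: LiOH, THF/H2O, 0 °C → rt; then 1 M HCl to pH 3
Reagents that add atoms: lithium hydroxide [Li+].[OH-]
Why: Saponification of the methyl ester at low temperature, where conjugate addition of hydroxide to the hindered acrylate is slow.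

**Nonenolide, key step and endgame**

Step 17
Reactants: 23 tiglate with free C10 hydroxyl; 26 2-{[(4-methoxybenzyl)oxy]methyl}prop-2-enoic acid
Product: 28 (3R,5R,6R)-8-[(tert-butyldimethylsilyl)oxy]-6-[(1S)-1-[(tert-butyldimethylsilyl)oxy]prop-2-en-1-yl]-3-methyl-7-methylidene-5-{[(2E)-2-methylbut-2-enoyl]oxy}oct-1-yn-3-yl 2-{[(4-methoxybenzyl)oxy]methyl}prop-2-enoate, via acid chloride 27 (not isolated)
Conditions: 26, 1-chloro-N,N,2-trimethylprop-1-en-1-amine, CH2Cl2, 0 °C; then 23, Et3N, DMAP, CH2Cl2, 0 → 40 °C
Reagents that add atoms: none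
Why: The acid chloride 27, made under neutral conditions that spare the PMB ether, acylates the only remaining free hydroxyl, the tertiary propargylic one, under DMAP catalysis (nucleophilic acyl-transfer catalysis), a standard way to esters of tertiary propargylic alcohols.

Step 18
Reactants: 28 propargylic diester
Product: 29 (3R,5R,6R)-8-[(tert-butyldimethylsilyl)oxy]-6-[(1S)-1-[(tert-butyldimethylsilyl)oxy]prop-2-en-1-yl]-3-methyl-7-methylidene-5-{[(2E)-2-methylbut-2-enoyl]oxy}-2-oxooctan-3-yl 2-{[(4-methoxybenzyl)oxy]methyl}prop-2-enoate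
Conditions: Ph3PAuCl (5 mol %), AgSbF6 (5 mol %), 1,4-dioxane/H2O (20:1), rt
Reagents that add atoms: water O
Why: Gold-catalysed hydration of a propargylic ester with neighbouring-group help: the ester carbonyl attacks the gold-activated alkyne 5-exo-dig and water opens the dioxolenium intermediate, which gives the Markovnikov methyl ketone with the acyl group back on the C10 oxygen (the α-acyloxy ketone); alkenes, silyl ethers and the PMB ether are not activated by the soft gold cation.

Step 19
Reactants: 29 open-chain α-acyloxy ketone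
Product: 30 (3Z,5S,6R,7R,9R)-9-acetyl-5-[(tert-butyldimethylsilyl)oxy]-6-{3-[(tert-butyldimethylsilyl)oxy]prop-1-en-2-yl}-3-{[(4-methoxybenzyl)oxy]methyl}-9-methyl-2-oxo-2,5,6,7,8,9-hexahydrooxonin-7-yl (2E)-2-methylbut-2-enoate
Conditions: second-generation Hoveyda–Grubbs catalyst RuCl2(H2IMes)(=CH–C6H4-2-OiPr) (15 mol %), toluene (1 mM), 80 °C
Reagents that add atoms: none
Why: Ring-closing metathesis of the C6 vinyl group with the acrylate methylene releases ethene and closes the nine-membered lactone, whose ring size allows only the Z trisubstituted enoate; the 1,1-disubstituted C11=C13 alkene and the tiglate can give no unstrained ring, the C6 oxygen stays silylated so that no butenolide can form, and the quaternary C10 and the three substituted centres C6–C8 should help the chain to fold.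

Step 20
Reactants: 30 (Z)-nonenolide with the C10 acetyl group
Product: 32 furanone-bridged cyclodecadiene bis-silyl ether (6S,7R,8R,10R), via bridged hemiketal 31 (not isolated)
Conditions: LiN(SiMe3)2 (2.2 equiv), THF, −78 → −20 °C; AcOH quench; then TsOH·H2O (cat.), CH2Cl2, 0 °C → rt
Reagents that add atoms: none
Why: LiN(SiMe3)2 deprotonates the methyl ketone at C2, its only enolisable position because C10 is quaternary, and the enolate adds to the lactone carbonyl C3, held two atoms away through O–C10; the adduct 31 (a bridged hemiketal that may equilibrate with the ring-opened hydroxy 1,3-diketone, both already containing the ten-membered carbocycle) loses water under acid to give the vinylogous ester. The closest known reaction is the base-induced cyclisation of α-acyloxy ketones to 3(2H)-furanones, an intramolecular Claisen condensation followed by cyclodehydration. The furanone ring closes by 5-exo-trig C–C bond formation (C2–C3) with its ring oxygen already in place, and the same bond closes the ten-membered carbocycle by turning the O-linked nine-membered ring into the C-linked ring, so that no direct medium-ring C–C closure is needed. No stereocentre is formed: C6, C7, C8 and C10 are carried through and the Z geometry of C4=C5 is fixed by the ring. The step needs enolisation of the ketone in preference to γ-deprotonation of the enoate (C6–H) or the tiglate, and attack on the lactone and not on the tiglate; the higher kinetic acidity of the methyl ketone at −78 °C and a five-membered against a seven-membered transition state should secure both. Two equivalents of base are used because the 1,3-dicarbonyl product is more acidic than the ketone.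

Step 21
Reactants: 32 furanone-bridged bis-silyl ether
Product: 33 6,12-diol (6S,7S,8R,10R; same geometry as 32 and the C7 label changes only through the CIP priorities)
Conditions: HF·pyridine, pyridine, THF, 0 °C → rt
Reagents that add atoms: none
Why: Buffered HF·pyridine cleaves both silyl ethers (Si–F bond formation) under mildly acidic conditions, which avoids the 1,3-migration of the tiglate from O8 to O6 that a basic fluoride source could cause.

Step 22
Reactants: 33 6,12-diol
Product: 35 15-O-PMB α-methylene lactone (6S,7R,8R,10R), via lactol 34 (not isolated)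
Conditions: TEMPO (cat.), PhI(OAc)2 (2.5 equiv), CH2Cl2, rt
Reagents that add atoms: none
Why: TEMPO/PhI(OAc)2 oxidative lactonisation: the primary allylic alcohol is oxidised to the enal, which is trapped by the cis C6 hydroxyl as lactol 34 and oxidised on to the α-methylene lactone; the secondary allylic C6 hydroxyl is oxidised far more slowly and is consumed by lactol formation.

Step 23
Reactants: 35 15-O-PMB α-methylene lactone
Product: 36 target CNP0269689.6
Conditions: DDQ, CH2Cl2/pH 7 phosphate buffer (10:1), 0 °C
Reagents that add atoms: none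
Why: DDQ removes the PMB ether by benzylic oxidation and hydrolysis of the oxocarbenium ion (oxidative PMB cleavage); the furanone, the enoate and the lactone are electron-poor and should not react.

**Compound list**

1 | (R)-citramalic acid, (2R)-2-hydroxy-2-methylbutanedioic acid | OC(=O)[C@@](C)(CC(=O)O)O | starting material
2 | 2-[(4R)-2,2,4-trimethyl-5-oxo-1,3-dioxolan-4-yl]acetic acid | O=C1OC(C)(C)O[C@]1(C)CC(=O)O | intermediate
3 | (5R)-5-(2-hydroxyethyl)-2,2,5-trimethyl-1,3-dioxolan-4-one | O=C1OC(C)(C)O[C@]1(C)CCO | intermediate (not isolated)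
4 | (3R)-3-hydroxy-3-methyloxolan-2-one | O=C1OCC[C@@]1(C)O | intermediate
5 | (3R)-3-methyloxolane-2,3-diol, lactol as anomers | OC1OCC[C@@]1(C)O | intermediate
6 | (3R)-3-methylpent-4-yne-1,3-diol | C#C[C@](C)(O)CCO | intermediate
7 | (3R)-3-hydroxy-3-methylpent-4-ynal, fragment A | C#C[C@](C)(O)CC=O | intermediate
8 | (2S)-but-3-ene-1,2-diol | C=C[C@H](O)CO | starting material
9 | (3S)-3,4-bis[(tert-butyldimethylsilyl)oxy]but-1-ene | C=C[C@H](O[Si](C)(C)C(C)(C)C)CO[Si](C)(C)C(C)(C)C | intermediate
10 | (2S)-2-[(tert-butyldimethylsilyl)oxy]but-3-en-1-ol | C=C[C@H](O[Si](C)(C)C(C)(C)C)CO | intermediate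
11 | (2S)-2-[(tert-butyldimethylsilyl)oxy]but-3-enal | C=C[C@H](O[Si](C)(C)C(C)(C)C)C=O | intermediate
12 | methyl propiolate | C#CC(=O)OC | starting material
13 | methyl 2-(diisobutylalumanyl)prop-2-enoate | C=C(C(=O)OC)[Al](CC(C)C)CC(C)C | intermediate (not isolated)
14 | methyl (4S)-4-[(tert-butyldimethylsilyl)oxy]-3-hydroxy-2-methylidenehex-5-enoate, C3 epimers | C=C[C@H](O[Si](C)(C)C(C)(C)C)C(O)C(=C)C(=O)OC | intermediate
15 | methyl (2Z,4S)-2-(bromomethyl)-4-[(tert-butyldimethylsilyl)oxy]hexa-2,5-dienoate, fragment B | C=C[C@H](O[Si](C)(C)C(C)(C)C)/C=C(\CBr)C(=O)OC | intermediate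
16 | methyl (2Z,4S)-4-[(tert-butyldimethylsilyl)oxy]-2-[(dibromoindiganyl)methyl]hexa-2,5-dienoate | C=C[C@H](O[Si](C)(C)C(C)(C)C)/C=C(\C[In](Br)Br)C(=O)OC | intermediate (not isolated)
17 | methyl (3R,4R,6R)-3-[(1S)-1-[(tert-butyldimethylsilyl)oxy]prop-2-en-1-yl]-4,6-dihydroxy-6-methyl-2-methylideneoct-7-ynoate | C#C[C@](C)(O)C[C@@H](O)[C@@H](C(=C)C(=O)OC)[C@@H](O[Si](C)(C)C(C)(C)C)C=C | intermediate (not isolated)
18 | (4R,5R)-4-[(1S)-1-[(tert-butyldimethylsilyl)oxy]prop-2-en-1-yl]-5-[(2R)-2-hydroxy-2-methylbut-3-yn-1-yl]-3-methylideneoxolan-2-one | C#C[C@](C)(O)C[C@H]1OC(=O)C(=C)[C@H]1[C@@H](O[Si](C)(C)C(C)(C)C)C=C | intermediate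
19 | (3R,5R,6R)-6-[(1S)-1-[(tert-butyldimethylsilyl)oxy]prop-2-en-1-yl]-3-methyl-7-methylideneoct-1-yne-3,5,8-triol | C#C[C@](C)(O)C[C@@H](O)[C@@H](C(=C)CO)[C@@H](O[Si](C)(C)C(C)(C)C)C=C | intermediate
20 | (3R,5R,6R)-8-[(tert-butyldimethylsilyl)oxy]-6-[(1S)-1-[(tert-butyldimethylsilyl)oxy]prop-2-en-1-yl]-3-methyl-7-methylideneoct-1-yne-3,5-diol | C#C[C@](C)(O)C[C@@H](O)[C@@H](C(=C)CO[Si](C)(C)C(C)(C)C)[C@@H](O[Si](C)(C)C(C)(C)C)C=C | intermediate
21 | tiglic acid, (2E)-2-methylbut-2-enoic acid | C/C=C(\C)C(=O)O | starting material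
22 | (2E)-2-methylbut-2-enoic 2,4,6-trichlorobenzoic anhydride | C/C=C(\C)C(=O)OC(=O)c1c(Cl)cc(Cl)cc1Cl | intermediate (not isolated)
23 | (3R,5R,6R)-8-[(tert-butyldimethylsilyl)oxy]-6-[(1S)-1-[(tert-butyldimethylsilyl)oxy]prop-2-en-1-yl]-3-hydroxy-3-methyl-7-methylideneoct-1-yn-5-yl (2E)-2-methylbut-2-enoate | C#C[C@](C)(O)C[C@@H](OC(=O)/C(C)=C/C)[C@@H](C(=C)CO[Si](C)(C)C(C)(C)C)[C@@H](O[Si](C)(C)C(C)(C)C)C=C | intermediate
24 | methyl 2-(bromomethyl)prop-2-enoate | C=C(CBr)C(=O)OC | starting material
25 | methyl 2-{[(4-methoxybenzyl)oxy]methyl}prop-2-enoate | C=C(COCc1ccc(OC)cc1)C(=O)OC | intermediate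
26 | 2-{[(4-methoxybenzyl)oxy]methyl}prop-2-enoic acid, fragment C | C=C(COCc1ccc(OC)cc1)C(=O)O | intermediate
27 | 2-{[(4-methoxybenzyl)oxy]methyl}prop-2-enoyl chloride | C=C(COCc1ccc(OC)cc1)C(Cl)=O | intermediate (not isolated)
28 | (3R,5R,6R)-8-[(tert-butyldimethylsilyl)oxy]-6-[(1S)-1-[(tert-butyldimethylsilyl)oxy]prop-2-en-1-yl]-3-methyl-7-methylidene-5-{[(2E)-2-methylbut-2-enoyl]oxy}oct-1-yn-3-yl 2-{[(4-methoxybenzyl)oxy]methyl}prop-2-enoate | C#C[C@](C)(OC(=O)C(=C)COCc1ccc(OC)cc1)C[C@@H](OC(=O)/C(C)=C/C)[C@@H](C(=C)CO[Si](C)(C)C(C)(C)C)[C@@H](O[Si](C)(C)C(C)(C)C)C=C | intermediate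
29 | (3R,5R,6R)-8-[(tert-butyldimethylsilyl)oxy]-6-[(1S)-1-[(tert-butyldimethylsilyl)oxy]prop-2-en-1-yl]-3-methyl-7-methylidene-5-{[(2E)-2-methylbut-2-enoyl]oxy}-2-oxooctan-3-yl 2-{[(4-methoxybenzyl)oxy]methyl}prop-2-enoate | CC(=O)[C@](C)(OC(=O)C(=C)COCc1ccc(OC)cc1)C[C@@H](OC(=O)/C(C)=C/C)[C@@H](C(=C)CO[Si](C)(C)C(C)(C)C)[C@@H](O[Si](C)(C)C(C)(C)C)C=C | intermediate
30 | (3Z,5S,6R,7R,9R)-9-acetyl-5-[(tert-butyldimethylsilyl)oxy]-6-{3-[(tert-butyldimethylsilyl)oxy]prop-1-en-2-yl}-3-{[(4-methoxybenzyl)oxy]methyl}-9-methyl-2-oxo-2,5,6,7,8,9-hexahydrooxonin-7-yl (2E)-2-methylbut-2-enoate, the nonenolide | CC(=O)[C@@]1(C)C[C@@H](OC(=O)/C(C)=C/C)[C@@H](C(=C)CO[Si](C)(C)C(C)(C)C)[C@@H](O[Si](C)(C)C(C)(C)C)/C=C(/COCc2ccc(OC)cc2)C(=O)O1 | intermediate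
31 | bridged hemiketal: 32 with C2 as CH2 and a hydroxyl on C3 cis to the C10 methyl on the five-membered ring | C=C(CO[Si](C)(C)C(C)(C)C)[C@H]1[C@@H](O[Si](C)(C)C(C)(C)C)/C=C(/COCc3ccc(OC)cc3)[C@@]2(O)CC(=O)[C@@](C)(C[C@H]1OC(=O)/C(C)=C/C)O2 | intermediate (not isolated)
32 | (4Z,6S,7R,8R,10R)-6,12-bis[(tert-butyldimethylsilyl)oxy]-15-[(4-methoxybenzyl)oxy]-1-oxo-3,10-epoxygermacra-2,4,11(13)-trien-8-yl (2E)-2-methylbut-2-enoate (carbocycle numbering) | C=C(CO[Si](C)(C)C(C)(C)C)[C@H]1[C@@H](O[Si](C)(C)C(C)(C)C)/C=C(/COCc3ccc(OC)cc3)C2=CC(=O)[C@@](C)(C[C@H]1OC(=O)/C(C)=C/C)O2 | intermediate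
33 | (4Z,6S,7S,8R,10R)-6,12-dihydroxy-15-[(4-methoxybenzyl)oxy]-1-oxo-3,10-epoxygermacra-2,4,11(13)-trien-8-yl (2E)-2-methylbut-2-enoate, same geometry as 32 | C=C(CO)[C@H]1[C@@H](O)/C=C(/COCc3ccc(OC)cc3)C2=CC(=O)[C@@](C)(C[C@H]1OC(=O)/C(C)=C/C)O2 | intermediate
34 | 12,6-lactol of 33 (C12 hemiacetal, anomers) | C=C1C(O)O[C@H]2/C=C(/COCc4ccc(OC)cc4)C3=CC(=O)[C@@](C)(C[C@@H](OC(=O)/C(C)=C/C)[C@@H]12)O3 | intermediate (not isolated)
35 | (4Z,6S,7R,8R,10R)-15-[(4-methoxybenzyl)oxy]-1-oxo-3,10-epoxygermacra-2,4,11(13)-trien-12,6-olid-8-yl (2E)-2-methylbut-2-enoate | C=C1C(=O)O[C@H]2/C=C(/COCc4ccc(OC)cc4)C3=CC(=O)[C@@](C)(C[C@@H](OC(=O)/C(C)=C/C)[C@@H]12)O3 | intermediate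
36 | CNP0269689.6, (4Z,6S,7R,8R,10R)-15-hydroxy-1-oxo-3,10-epoxygermacra-2,4,11(13)-trien-12,6-olid-8-yl (2E)-2-methylbut-2-enoate | C=C1C(=O)O[C@H]2/C=C(/CO)C3=CC(=O)[C@@](C)(C[C@@H](OC(=O)/C(C)=C/C)[C@@H]12)O3 | target

**Step count**

Total: 23 steps. Longest linear sequence: 16 steps (steps 1–5, 11–14, 17–23).

**Steps most likely to fail**

1. Step 19 (ring-closing metathesis to the nonenolide). The ruthenium alkylidene at C5 must close onto an electron-poor 1,1-disubstituted acrylate inside a strained nine-membered lactone that has to adopt the s-cis ester conformation. Ring closure may therefore be slower than intermolecular metathesis at the vinyl group (oligomers) and catalyst decay. Fallback: it sets out from 29 and comes back at 32. The Claisen condensation and cyclodehydration of step 20 (LiN(SiMe3)2, THF, −78 °C; then TsOH) are run on the open-chain α-acyloxy ketone 29, the classical case of this furanone synthesis, to give the open-chain 5-alkenyl-3(2H)-furanone F1. Ring-closing metathesis of F1 between the C6 vinyl group and the C4 methylene (same ruthenium catalyst, high dilution) then closes the ten-membered carbocycle directly, without the ester conformational penalty. This fallback gives up the lactone as ring template and keeps only the C2–C3 Claisen bond.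

2. Step 11 (Barbier union). The C6 silyloxy centre may bias the two faces of C7 only weakly, which would give a mixture of C7/C8 pairs, and the allylindium may lose silanolate by 1,4-elimination. Fallback: it sets out again from 7 and 15 and comes back at 18, and it replaces substrate control by ligand control. A Nozaki–Hiyama–Kishi-type allylation with stoichiometric CrCl2, a chiral oxazoline–sulfonamide ligand and Et3N in THF at rt is used; the allylchromium species of 2-(bromomethyl)alk-2-enoates are likewise cis-lactone selective, and the ligand enantiomer is chosen to reinforce the C6 bias. The chromium alkoxide gives 17 on work-up, which lactonises to 18 as in step 11; the fallback makes no new compound (F0).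

3. Step 20 (Claisen condensation on the nonenolide). With two equivalents of strong base, deprotonation at C6–H (γ to the lactone carbonyl) or at the tiglate γ-methyl may compete, with loss of the Z geometry or β-elimination of the C6 silyloxy group, and the amide base may open the strained lactone. Fallback: it sets out from 30 and comes back at 32. Soft enolisation with Me3SiOTf/Et3N (CH2Cl2, −78 °C) gives the trimethylsilyl enol ether of the methyl ketone F2 without any strong base. Anhydrous fluoride ((Me2N)3S+ Me3SiF2−, THF, −78 °C) then releases the enolate in the absence of excess base for the same 5-exo Claisen closure, and the acid treatment of step 20 gives 32.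

**Further compounds**

F1 | step 19 | open-chain furanone: (2R)-2-methyl-5-(3-[(4-methoxybenzyl)oxy]prop-1-en-2-yl)furan-3(2H)-one carrying on C2 the C9–C5 chain of 29 (8-O-tigloyl, 6-OTBS, 12-OTBS, C6 vinyl) | C=C(COCc2ccc(OC)cc2)C1=CC(=O)[C@@](C)(C[C@@H](OC(=O)/C(C)=C/C)[C@@H](C(=C)CO[Si](C)(C)C(C)(C)C)[C@@H](O[Si](C)(C)C(C)(C)C)C=C)O1
F0 | step 11 | none | none
F2 | step 20 | trimethylsilyl enol ether of 30 (C1=C2 enol ether, otherwise as 30) | C=C(O[Si](C)(C)C)[C@@]1(C)C[C@@H](OC(=O)/C(C)=C/C)[C@@H](C(=C)CO[Si](C)(C)C(C)(C)C)[C@@H](O[Si](C)(C)C(C)(C)C)/C=C(/COCc2ccc(OC)cc2)C(=O)O1
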